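## Structural features

The target is a thymol-type aromatic monoterpenoid, and thymol numbering is used throughout. The benzene ring (C1–C6) carries CH3 at C1, the oxygen of the tiglate ((E)-2-methylbut-2-enoate) at C3, the side chain at C4 and OCH3 at C6, with H at C2 and C5. The side chain hangs on one fully substituted carbon, C8. C8 is bound to C4, to the oxirane oxygen O8, to the oxirane methylene C9, and to the methylene C10 that carries the isobutyrate through O10. The oxirane (O8, C8, C9) is the only non-aromatic ring.

C8 (R) is the only stereocentre, so no neighbouring centre can relay configuration. Two of its substituents, C9H2–O and C10H2–O, differ only in what the oxygen is bound to.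

The fragile groups are:
- the tertiary benzylic epoxide on an electron-rich ring, which can ionise, rearrange in the Meinwald sense, or be attacked by the isobutyrate carbonyl under acid or Lewis acid;
- the aryl tiglate, an activated ester that is easily cleaved or passed to a neighbouring alkoxide;
- the latent phenol, which if freed would push the epoxide open through an ortho-quinone methide and erase C8.

The real difficulty is therefore the absolute configuration at an almost symmetric tetrasubstituted carbon, plus the placing of three different oxygen functions (epoxide, alkyl ester, aryl ester) without acyl scrambling.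

The key step exploits the hidden mirror plane of the C9–C8–C10 unit. If C9 is bound to O10 instead of O8, the atoms O10, C9, C8 and C10 form an achiral oxetane ring. With the isobutyryl group parked on O8, this oxetane is a constitutional isomer of the target. The route builds this easier four-membered skeleton first and converts it into the oxirane skeleton by strain-driven, catalyst-controlled cleavage of C9–O10.

## Logic of the disconnections

**13 ⇒ 11 (through 12).** The bonds cut are O8–C9 of the oxirane and the acyl–O10 bond. C9 receives bromine and the isobutyryl group returns to O8. The cut is made here so that the fragile epoxide appears only in the last step, under mild base, with no acylation afterwards. The gain is that the epoxide ring and the final position of the alkyl ester both follow from one deprotonation. The demand is that the O8 alkoxide of 12 must displace bromide from C9 faster than it attacks the aryl ester carbonyl. Bonds to C8 must stay untouched.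

**11 ⇒ 9 (through 10), the key disconnection.** C9–Br is cut and C9–O10 is re-formed. C9 and C10 become equivalent, the only stereocentre disappears, and 9 has a mirror plane and the molecular formula of 13. In one sentence, the route is the enantioselective bromide opening of 9, an achiral ring isomer of 13. That sentence does not fit an alkene epoxidation route. The gain is the loss of the stereocentre and of the need to tell two CH2O arms apart by protecting groups. The ring oxygen serves as protecting group for O10 and as latent leaving group at C9. The demand is a catalyst that distinguishes two enantiotopic CH2 groups, and conditions that spare two esters and the tertiary benzylic C8–O8 bond.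

**9 ⇒ 7 + 8.** The acyl–O8 bond is cut. Parking the isobutyryl group on O8 blocks the tertiary alcohol during the silyl bromide step and stores the acyl group one atom from its final place. The demand is acylation of a tertiary alcohol without transfer of the aryl ester.

**7 ⇒ 5 + 6.** The acyl–O3 bond is cut. The tiglate must be in place before any epoxide exists, since a free phenol next to the epoxide is not tolerable. The demand is phenol-over-tertiary-alcohol selectivity and retention of the E geometry brought in by 6.

**5 ⇒ 2 + 3 (through 4).** The C4–C8 bond is cut. One carbonyl addition delivers C8, C9, C10, O8 and O10 at once. The demand is an aryl anion at C4 next to an unprotected phenoxide, and a neutral work-up.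

**2 ⇒ 1.** The C4–Br bond is cut. The demand is bromination ortho to OH and para to CH3 only.

## Other disconnections considered

**Alternative 1:** This is the first plan that comes to mind. Both C–O bonds of the oxirane are cut back to a C8=C9 alkene. The forward key step is a Katsuki–Sharpless epoxidation of the 2-arylallyl alcohol A1 to the epoxy alcohol A2, followed by isobutyrylation.
- A2 is a tertiary benzylic epoxide on an electron-rich ring. It would have to survive a Lewis acidic titanium alkoxide medium that offers isopropoxide and tartrate as nucleophiles at C8.
- Titanium alkoxides also catalyse transesterification of the aryl tiglate.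
- A1 needs its own multistep assembly (cross-coupling or ketone methylenation, with phenol protection and release), so C8=C9 is made only to be oxidised.
- The chosen plan never exposes the epoxide to a Lewis acid and obtains the whole side chain from one addition.

**Alternative 2:** C8–C9 and O8–C9 are cut. The forward key step is a catalytic asymmetric Corey–Chaykovsky methylene transfer to the α-acyloxy ketone A3.
- The ylide is basic and nucleophilic, while A3 is easily enolised at C10 and carries an activated aryl ester ortho to the carbonyl.
- The betaine alkoxide at O8 sits between two acyl donors and has a slower leaving group than bromide.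
- A3 itself needs a Fries-type acylation and an α-oxygenation.
- The chosen plan meets the same alkoxide only once, with the best available leaving group and no external nucleophile.

**Alternative 3:** The acyl–O10 bond is cut back to the symmetric triol A4. The forward key step is an enzymatic or organocatalytic desymmetrising mono-isobutyrylation to the monoester A5, then sulfonylation of the remaining primary alcohol and closure.
- It uses the same hidden symmetry, but the two arms of A5 differ only by an acyl group. That group can wander between the primary oxygens through a six-membered orthoacid, which racemises C8.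
- One more activation step is needed.
- A4 requires addition to a protected dihydroxyacetone and an acidic deprotection that the tertiary benzylic alcohol resists poorly.
- In the chosen plan the arms become CH2Br and CH2O, which cannot exchange, and ring strain replaces the activation step.

Key step: step 5

Assumption: the sense of induction of the squaramide on 9 cannot be derived with certainty. The catalyst enantiomer that attacks the pro-S CH2 group and gives (S)-11 is meant, both antipodes being accessible from L- or D-tert-leucine.

## Steps

Step 1
Reactants: 1 4-methoxy-3-methylphenol
Product: 2 2-bromo-4-methoxy-5-methylphenol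
Conditions: NBS (1.0 equiv), i-Pr2NH (0.1 equiv), CH2Cl2, 0 °C
Reagents that add atoms: N-bromosuccinimide, O=C1CCC(=O)N1Br
Why: Electrophilic aromatic bromination in its amine-mediated, ortho-to-OH selective form; the free OH is the strongest donor, its para position is blocked by OCH3, and of the two ortho positions the one between OH and CH3 is shielded while the other is also para to CH3, so bromine should enter only there.

Step 2
Reactants: 2 2-bromo-4-methoxy-5-methylphenol; 3 oxetan-3-one
Product: 5 2-(3-hydroxyoxetan-3-yl)-4-methoxy-5-methylphenol, via O,C-dilithiated phenol 4 (not isolated)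
Conditions: n-BuLi (2.2 equiv), THF, −78 to −40 °C; then 3, −78 to 0 °C; aq. NH4Cl
Reagents that add atoms: none
Why: Deprotonation followed by bromine–lithium exchange gives 4, which adds 1,2 to the strained, strongly electrophilic and poorly enolisable ketone 3 (organolithium addition to a ketone). This one C4–C8 bond formation brings in C8, C9, C10, O8 and O10, and no stereocentre arises because 5 has a mirror plane. The neutral quench avoids acid-induced attack of the phenol on the oxetane.

Step 3
Reactants: 5 2-(3-hydroxyoxetan-3-yl)-4-methoxy-5-methylphenol; 6 (E)-2-methylbut-2-enoyl chloride (tigloyl chloride)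
Product: 7 2-(3-hydroxyoxetan-3-yl)-4-methoxy-5-methylphenyl (E)-2-methylbut-2-enoate
Conditions: 6 (1.05 equiv), Et3N (1.3 equiv), CH2Cl2, −20 to 0 °C
Reagents that add atoms: none
Why: Chemoselective O-acylation of a phenol with an acid chloride under amine base; the acidic, unhindered phenol reacts, whereas the tertiary alcohol does not react with an α-branched conjugated acid chloride without a nucleophilic catalyst. Et3N cannot deprotonate O8–H, so no acyl migration is triggered, and the E geometry is that of 6.

Step 4
Reactants: 7 2-(3-hydroxyoxetan-3-yl)-4-methoxy-5-methylphenyl (E)-2-methylbut-2-enoate; 8 2-methylpropanoic anhydride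
Product: 9 4-methoxy-5-methyl-2-[3-(2-methylpropanoyloxy)oxetan-3-yl]phenyl (E)-2-methylbut-2-enoate
Conditions: 8 (2 equiv), DMAP (0.2 equiv), Et3N (3 equiv), CH2Cl2, rt
Reagents that add atoms: none
Why: DMAP-catalysed acylation of a tertiary alcohol with an anhydride; two substituents of C8 are tied back in the four-membered ring, which makes O8–H more accessible than in an open tertiary carbinol. The conjugated, α-branched ester of an electron-rich phenol is a poor acyl donor towards DMAP, so scrambling should stay minor. Compound 9 is achiral and a constitutional isomer of the target.

Step 5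
Reactants: 9 4-methoxy-5-methyl-2-[3-(2-methylpropanoyloxy)oxetan-3-yl]phenyl (E)-2-methylbut-2-enoate
Product: 11 2-[(2S)-1-bromo-3-hydroxy-2-(2-methylpropanoyloxy)propan-2-yl]-4-methoxy-5-methylphenyl (E)-2-methylbut-2-enoate, via primary trimethylsilyl ether 10 (not isolated)
Conditions: TMSBr (1.3 equiv, freshly distilled), chiral tert-leucine 2-arylpyrrolidine-amide squaramide (5–10 mol %), t-BuOMe, −78 °C (to −40 °C if slow); then aq. citric acid, THF, 0 °C
Reagents that add atoms: bromotrimethylsilane, C[Si](C)(C)Br
Why: This is the enantioselective desymmetrising opening of a prochiral 3,3-disubstituted oxetane with TMSBr under chiral hydrogen-bond-donor (squaramide) catalysis, a known reaction type for such oxetanes. Mechanism: the squaramide binds the bromide of TMSBr and thereby raises the Lewis acidity of silicon, the oxetane oxygen O10 (the most basic oxygen of 9) is silylated, and the catalyst-bound bromide is delivered in an SN2 step to one of the two enantiotopic CH2 groups of the silyloxetanium ion. About 25 kcal/mol of ring strain is released, which makes the C9–O10 cleavage irreversible at low temperature. No ring is closed; the ring (O10, C9, C8, C10) is opened, so C9 becomes an electrophile and O10 stays as a masked nucleophile on C10. C8 becomes stereogenic without any bond to it being touched, and its configuration is controlled by the catalyst alone, which has to tell the flat arene (cation–π contact with the catalyst aryl group) from the acyloxy group, attack at the pro-S CH2 giving (S)-10. The step needs selectivity for the oxetane over two esters, the aryl methyl ether and the tertiary benzylic C8–O8 bond, and this is secured by the low temperature, the higher basicity of the oxetane oxygen, and the angle strain and inductive destabilisation of a cation at C8 inside a four-membered ring. Participation of the O8 ester carbonyl would erode the selectivity, but the O8–C8–C9–O10 dihedral angle is locked near 120° by the ring, so that carbonyl oxygen cannot reach the backside of C9–O10, and dry, HBr-free TMSBr suppresses the uncatalysed path. The citric acid work-up removes the labile primary TMS group, and any drift of the acyl group from O8 to O10 at this stage is harmless because both isomers converge in step 6.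

Step 6
Reactants: 11 2-[(2S)-1-bromo-3-hydroxy-2-(2-methylpropanoyloxy)propan-2-yl]-4-methoxy-5-methylphenyl (E)-2-methylbut-2-enoate
Product: 13 [(2R)-2-{5-methoxy-4-methyl-2-[(E)-2-methylbut-2-enoyloxy]phenyl}oxiran-2-yl]methyl 2-methylpropanoate = CNP0256150.1, via tertiary bromohydrin 12 (not isolated)
Conditions: Cs2CO3 (1.5 equiv, dry), MeCN, 0 °C to rt
Reagents that add atoms: none
Why: Cascade of two known base-induced events: the C10 alkoxide takes the isobutyryl group from the crowded tertiary O8 (1,2-O→O acyl migration through a five-membered orthoacid anion), and the O8 alkoxide of 12 then displaces bromide from C9 (3-exo-tet Williamson-type halohydrin closure, irreversible and accelerated by the gem-disubstitution at C8). No bond to C8 is made or broken, so the configuration set in step 5 is kept and the descriptor changes from S to R only because the priorities change. The closure has to outrun attack of the hindered O8 alkoxide on the conjugated, α-branched and therefore sluggish tiglate carbonyl as well as the slower 4-exo-tet return to 9, and a heterogeneous carbonate in an aprotic solvent should leave both esters and the epoxide untouched.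

## Compound list

1 | 4-methoxy-3-methylphenol | COc1ccc(O)cc1C | starting material
2 | 2-bromo-4-methoxy-5-methylphenol | Oc1cc(C)c(OC)cc1Br | intermediate
3 | oxetan-3-one | O=C1COC1 | starting material
4 | lithium 2-lithio-4-methoxy-5-methylphenolate | [Li]Oc1cc(C)c(OC)cc1[Li] | intermediate
5 | 2-(3-hydroxyoxetan-3-yl)-4-methoxy-5-methylphenol | Oc1cc(C)c(OC)cc1C1(O)COC1 | intermediate
6 | (E)-2-methylbut-2-enoyl chloride (tigloyl chloride) | C/C=C(\C)C(=O)Cl | starting material
7 | 2-(3-hydroxyoxetan-3-yl)-4-methoxy-5-methylphenyl (E)-2-methylbut-2-enoate | C/C=C(\C)C(=O)Oc1cc(C)c(OC)cc1C1(O)COC1 | intermediate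
8 | 2-methylpropanoic anhydride | CC(C)C(=O)OC(=O)C(C)C | starting material
9 | 4-methoxy-5-methyl-2-[3-(2-methylpropanoyloxy)oxetan-3-yl]phenyl (E)-2-methylbut-2-enoate | C/C=C(\C)C(=O)Oc1cc(C)c(OC)cc1C1(OC(=O)C(C)C)COC1 | intermediate
10 | 2-[(2S)-1-bromo-2-(2-methylpropanoyloxy)-3-(trimethylsilyloxy)propan-2-yl]-4-methoxy-5-methylphenyl (E)-2-methylbut-2-enoate | C/C=C(\C)C(=O)Oc1cc(C)c(OC)cc1[C@](OC(=O)C(C)C)(CO[Si](C)(C)C)CBr | intermediate
11 | 2-[(2S)-1-bromo-3-hydroxy-2-(2-methylpropanoyloxy)propan-2-yl]-4-methoxy-5-methylphenyl (E)-2-methylbut-2-enoate | C/C=C(\C)C(=O)Oc1cc(C)c(OC)cc1[C@](OC(=O)C(C)C)(CO)CBr | intermediate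
12 | 2-[(2S)-1-bromo-2-hydroxy-3-(2-methylpropanoyloxy)propan-2-yl]-4-methoxy-5-methylphenyl (E)-2-methylbut-2-enoate | C/C=C(\C)C(=O)Oc1cc(C)c(OC)cc1[C@](O)(COC(=O)C(C)C)CBr | intermediate
13 | [(2R)-2-{5-methoxy-4-methyl-2-[(E)-2-methylbut-2-enoyloxy]phenyl}oxiran-2-yl]methyl 2-methylpropanoate (CNP0256150.1) | C/C=C(\C)C(=O)Oc1cc(C)c(OC)cc1[C@]1(COC(=O)C(C)C)CO1 | target

## Step count and least certain steps

Total step count: 6. Longest linear sequence: 6 (1 → 2 → 5 → 7 → 9 → 11 → 13).

**Step 5 (key step).**
- Most likely failure: poor discrimination between the two enantiotopic CH2 groups. Both substituents at C8 are large, and the two ester carbonyls compete with bromide for the hydrogen-bond donor.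
- A slow catalysed reaction is also possible, since C9 is a neopentyl-type carbon and the acyloxy group lowers the basicity of the oxetane oxygen. This would let a racemic background opening by traces of HBr take over.
- Fallback (resolution in place of desymmetrisation): it sets out from 9, which is opened without a chiral catalyst by MgBr2·OEt2 in Et2O/CH2Cl2 to the racemic bromo alcohol F1. A lipase chosen by screening, with vinyl acetate in t-BuOMe, acetylates the primary alcohol of the (R)-enantiomer to the acetate F2 and leaves the (S)-enantiomer. This is separated by chromatography and comes back to the route as 11. Only half of the material can be used, which is the price of this fallback.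

**Step 6.**
- Most likely failure: transfer of the tigloyl group from the aryl oxygen to the O8 alkoxide through a six-membered transition state, followed by alkylation of the liberated phenoxide by C9.
- Cleavage of the aryl ester by adventitious hydroxide is a second risk.
- Both compete with the closure from the same alkoxide, so changing the base alone cannot cure them.
- Fallback (aryl ester introduced last, without a free phenoxide): it sets out from 5. Allyl bromide and K2CO3 in acetone give the aryl allyl ether F3. Acylation with 8 as in step 4 gives the tertiary isobutyrate F4. Opening as in step 5 gives, through the trimethylsilyl ether F5, the (S)-bromo alcohol F6. Cs2CO3 in MeCN takes F6 through the bromohydrin F7 to the (R)-epoxide F8, now with no aryl ester next to the alkoxide. Pd(PPh3)4-catalysed hydrostannolysis of the allyl ether with Bu3SnH gives the covalent tin phenoxide F9. F9 donates far less strongly than a free phenoxide and is acylated in the same flask by 6, which brings the sequence back to the route at 13.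

**Step 4.**
- Most likely failure: sluggish acylation of the hindered tertiary alcohol, which leaves time for DMAP-mediated exchange of the two acyl groups between O3 and O8.
- Fallback (intramolecular delivery of the acyl group): it sets out from 5. Isobutyryl chloride and Et3N in CH2Cl2 at −20 °C give the aryl isobutyrate F10. LiHMDS in THF at −78 °C deprotonates O8–H, and the acyl group migrates from O3 to O8 through a six-membered tetrahedral intermediate, driven by formation of the more stable phenoxide, to give the lithium phenolate F11. This is kept cold to prevent loss of carboxylate and is trapped in the same flask by 6, which brings the sequence back to the route at 9 and bypasses 7.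

**Step 2.**
- Most likely failure: incomplete bromine–lithium exchange on the electron-rich phenoxide, or premature protonation of the poorly soluble dianion, so that debromination competes with addition.
- Acid-induced attack of the phenol on the oxetane during work-up is a second risk.
- Fallback (protected monoanion in place of the dianion): it sets out from 2. Benzyl bromide and K2CO3 in acetone give the benzyl ether F12. n-BuLi in THF at −78 °C gives the aryllithium F13, which adds to 3 to give the oxetanol F14. Hydrogenolysis (H2, Pd/C, EtOAc, neutral) removes the benzyl group and comes back to the route at 5.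

## Further compounds

F1 | step 5 | rac-2-[1-bromo-3-hydroxy-2-(2-methylpropanoyloxy)propan-2-yl]-4-methoxy-5-methylphenyl (E)-2-methylbut-2-enoate | C/C=C(\C)C(=O)Oc1cc(C)c(OC)cc1C(OC(=O)C(C)C)(CO)CBr
F2 | step 5 | 2-[(2R)-1-acetoxy-3-bromo-2-(2-methylpropanoyloxy)propan-2-yl]-4-methoxy-5-methylphenyl (E)-2-methylbut-2-enoate | C/C=C(\C)C(=O)Oc1cc(C)c(OC)cc1[C@@](OC(=O)C(C)C)(COC(C)=O)CBr
F3 | step 6 | 3-[5-methoxy-4-methyl-2-(prop-2-enyloxy)phenyl]oxetan-3-ol | C=CCOc1cc(C)c(OC)cc1C1(O)COC1
F4 | step 6 | 3-[5-methoxy-4-methyl-2-(prop-2-enyloxy)phenyl]oxetan-3-yl 2-methylpropanoate | C=CCOc1cc(C)c(OC)cc1C1(OC(=O)C(C)C)COC1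
F5 | step 6 | (2S)-1-bromo-2-[5-methoxy-4-methyl-2-(prop-2-enyloxy)phenyl]-3-(trimethylsilyloxy)propan-2-yl 2-methylpropanoate | C=CCOc1cc(C)c(OC)cc1[C@](OC(=O)C(C)C)(CO[Si](C)(C)C)CBr
F6 | step 6 | (2S)-1-bromo-3-hydroxy-2-[5-methoxy-4-methyl-2-(prop-2-enyloxy)phenyl]propan-2-yl 2-methylpropanoate | C=CCOc1cc(C)c(OC)cc1[C@](OC(=O)C(C)C)(CO)CBr
F7 | step 6 | (2S)-3-bromo-2-hydroxy-2-[5-methoxy-4-methyl-2-(prop-2-enyloxy)phenyl]propyl 2-methylpropanoate | C=CCOc1cc(C)c(OC)cc1[C@](O)(COC(=O)C(C)C)CBr
F8 | step 6 | {(2R)-2-[5-methoxy-4-methyl-2-(prop-2-enyloxy)phenyl]oxiran-2-yl}methyl 2-methylpropanoate | C=CCOc1cc(C)c(OC)cc1[C@]1(COC(=O)C(C)C)CO1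
F9 | step 6 | {(2R)-2-[5-methoxy-4-methyl-2-(tributylstannyloxy)phenyl]oxiran-2-yl}methyl 2-methylpropanoate | CCCC[Sn](CCCC)(CCCC)Oc1cc(C)c(OC)cc1[C@]1(COC(=O)C(C)C)CO1
F10 | step 4 | 2-(3-hydroxyoxetan-3-yl)-4-methoxy-5-methylphenyl 2-methylpropanoate | CC(C)C(=O)Oc1cc(C)c(OC)cc1C1(O)COC1
F11 | step 4 | lithium 4-methoxy-5-methyl-2-[3-(2-methylpropanoyloxy)oxetan-3-yl]phenolate | [Li]Oc1cc(C)c(OC)cc1C1(OC(=O)C(C)C)COC1
F12 | step 2 | 1-(benzyloxy)-2-bromo-4-methoxy-5-methylbenzene | Brc1cc(OC)c(C)cc1OCc1ccccc1
F13 | step 2 | [2-(benzyloxy)-5-methoxy-4-methylphenyl]lithium | [Li]c1cc(OC)c(C)cc1OCc1ccccc1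
F14 | step 2 | 3-[2-(benzyloxy)-5-methoxy-4-methylphenyl]oxetan-3-ol | OC1(COC1)c1cc(OC)c(C)cc1OCc1ccccc1
A1 | alternative 1 | 2-(3-hydroxyprop-1-en-2-yl)-4-methoxy-5-methylphenyl (E)-2-methylbut-2-enoate | C/C=C(\C)C(=O)Oc1cc(C)c(OC)cc1C(=C)CO
A2 | alternative 1 | 2-[(2S)-2-(hydroxymethyl)oxiran-2-yl]-4-methoxy-5-methylphenyl (E)-2-methylbut-2-enoate | C/C=C(\C)C(=O)Oc1cc(C)c(OC)cc1[C@]1(CO)CO1
A3 | alternative 2 | 4-methoxy-5-methyl-2-[2-(2-methylpropanoyloxy)acetyl]phenyl (E)-2-methylbut-2-enoate | C/C=C(\C)C(=O)Oc1cc(C)c(OC)cc1C(=O)COC(=O)C(C)C
A4 | alternative 3 | 4-methoxy-5-methyl-2-(1,2,3-trihydroxypropan-2-yl)phenyl (E)-2-methylbut-2-enoate | C/C=C(\C)C(=O)Oc1cc(C)c(OC)cc1C(O)(CO)CO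
A5 | alternative 3 | 2-[(2R)-1,2-dihydroxy-3-(2-methylpropanoyloxy)propan-2-yl]-4-methoxy-5-methylphenyl (E)-2-methylbut-2-enoate | C/C=C(\C)C(=O)Oc1cc(C)c(OC)cc1[C@](O)(COC(=O)C(C)C)CO
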